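A direct plan would take both rings from (+)-sclareolide A1 and cut the lactone down in four steps (methyl ketone, Baeyer–Villiger oxidation, methanolysis, iodination) to iodo alcohol A2. A2 would be joined to aryl iodide A3 by nickel cross-electrophile coupling to give A4. BF3 would then trigger four successive 1,2-shifts to the friedo skeleton A5, and methanolysis would free the phenol.
Its weakest steps would be these:
- The cationic shift cascade would have no control over where it stops or which proton is lost, so olefin isomers would have to be separated on AgNO3–silica.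
- The cross-electrophile coupling would have to engage a neopentyl iodide beside a free tertiary alcohol, which would invite reduction and elimination.
- The four-step excision of one carbon would add length without adding complexity.

The new route disconnects ring B at C8–C9 and the side chain at C11–aryl in one palladium cascade (numbering: ring A = C1–C5, C10; ring B = C5–C10; C11 = ArCH2). It exploits the fact that C9 is quaternary, with a methyl and a CH2Ar group, next to the methyl-bearing C8: a (Z)-3-iodobut-2-enyl chain on C5 adds 6-exo to an isopropenyl group on C10, and the neopentyl palladium is arylated. One operation closes ring B onto a monocyclic ring A, creates C9 and attaches the arene, so no cationic skeletal reorganisation, no coupling of a β-hydroxy alkyl iodide and no degradation of a side chain occur.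

Key step: step 6

Remark: the sense of induction in step 1 depends on the ligand enantiomer; the enantiomer that gives the (S)-configured adduct is assumed to be used.

Step 1
Reactants: 1 2-methylcyclohex-2-en-1-one
Product: 3 (S)-trimethyl{[2-methyl-3-(prop-1-en-2-yl)cyclohex-1-en-1-yl]oxy}silane, via bromomagnesium (S)-2-methyl-3-(prop-1-en-2-yl)cyclohex-1-en-1-olate 2 (not isolated)
Conditions: isopropenylMgBr (1.3 equiv), Cu(OTf)2 (5 mol %), chiral imidazolinium NHC precursor (6 mol %), Et2O, −30 °C; then TMSCl, Et3N, HMPA, −30 °C → rt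
Reagents that add atoms: isopropenylmagnesium bromide, C=C(C)[Mg]Br; chlorotrimethylsilane, C[Si](C)(C)Cl
Why: Copper-catalysed asymmetric conjugate addition of a Grignard reagent to an α-substituted cyclic enone, in which the chiral NHC–copper complex should deliver the isopropenyl group to one face of C3 (new stereocentre, S) and O-silylation of magnesium enolate 2 fixes the tetrasubstituted enol ether regiochemistry.

Step 2
Reactants: 4 but-2-yn-1-ol
Product: 6 (Z)-3-iodobut-2-en-1-ol, via sodium cyclic (Z)-alkenylaluminate (3-methyl-2,2-bis(2-methoxyethoxy)-2,5-dihydro-1,2-oxaaluminol-2-uide) 5 (not isolated)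
Conditions: Red-Al, THF, 0 °C → rt; then I2, −78 → 0 °C
Reagents that add atoms: iodine, II
Why: Hydroxyl-directed trans-hydroalumination of the propargylic alcohol places aluminium at C3 in the five-membered aluminate 5, and iodinolysis with retention should give the Z vinyl iodide (no stereocentre).

Step 3
Reactants: 6 (Z)-3-iodobut-2-en-1-ol
Product: 7 (Z)-1-bromo-3-iodobut-2-ene
Conditions: CBr4, PPh3, CH2Cl2, 0 °C
Reagents that add atoms: carbon tetrabromide, BrC(Br)(Br)Br
Why: Appel reaction, in which SN2 displacement at the primary allylic carbon should leave the vinyl iodide and the Z geometry untouched.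

Step 4
Reactants: 3 (S)-trimethyl{[2-methyl-3-(prop-1-en-2-yl)cyclohex-1-en-1-yl]oxy}silane, 7 (Z)-1-bromo-3-iodobut-2-ene
Product: 9 (2S,3S)-2-[(2Z)-3-iodobut-2-en-1-yl]-2-methyl-3-(prop-1-en-2-yl)cyclohexan-1-one, via lithium (S)-2-methyl-3-(prop-1-en-2-yl)cyclohex-1-en-1-olate 8 (not isolated)
Conditions: MeLi (1.0 equiv), THF, 0 °C → rt; then DMPU, 7, −78 → −20 °C
Reagents that add atoms: none
Why: Stork-type regeneration of the regiodefined lithium enolate 8 from the silyl enol ether, followed by SN2 alkylation with the allylic bromide anti to the pseudo-axial isopropenyl group, should set the quaternary centre C2 (S) with the two carbon chains 2,3-trans.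

Step 5
Reactants: 10 methyl 4-hydroxy-3-iodobenzoate
Product: 11 methyl 4-hydroxy-3-(4,4,5,5-tetramethyl-1,3,2-dioxaborolan-2-yl)benzoate
Conditions: B2pin2, PdCl2(dppf) (3 mol %), KOAc, 1,4-dioxane, 85 °C
Reagents that add atoms: bis(pinacolato)diboron, CC1(C)OB(OC1(C)C)B1OC(C)(C)C(C)(C)O1
Why: Miyaura borylation, in which the weak base KOAc should allow conversion of the aryl iodide into the pinacol boronate without Suzuki homocoupling, the ester and the free phenol being tolerated.

Step 6
Reactants: 9 (2S,3S)-2-[(2Z)-3-iodobut-2-en-1-yl]-2-methyl-3-(prop-1-en-2-yl)cyclohexan-1-one, 11 methyl 4-hydroxy-3-(4,4,5,5-tetramethyl-1,3,2-dioxaborolan-2-yl)benzoate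
Product: 13 methyl 4-hydroxy-3-{[(1S,4aS,8aS)-1,2,4a-trimethyl-5-oxo-1,4,4a,5,6,7,8,8a-octahydronaphthalen-1-yl]methyl}benzoate, via neopentyl σ-alkylpalladium(II) iodide (Pd on the CH2 group at C1 of the octalinone, phosphine ligands omitted) 12 (not isolated)
Conditions: Pd(OAc)2 (5 mol %), PPh3 (12 mol %), K3PO4 (3 equiv), 1,4-dioxane/H2O 9:1, 80 °C, 11 (1.5 equiv) added over 4 h
Reagents that add atoms: none
Why: Pd(0) inserts into the C–I bond of the (Z)-vinyl iodide with retention, the vinylpalladium adds syn across the isopropenyl group (Heck carbopalladation), and the σ-alkylpalladium 12, which has no β-hydrogen, is captured by transmetalation with boronate 11 and reductive elimination; the closest known reaction type is the domino Heck cyclization/Suzuki–Miyaura coupling (cyclization–anion capture). Ring B is closed in the 6-exo-trig mode, between the iodine-bearing carbon and the internal carbon of the isopropenyl group, which should be favoured over 7-endo because palladium is delivered to the unsubstituted CH2 terminus in an eclipsed six-membered array. The one new stereocentre is this quaternary carbon (C1 of the octalinone): the two side chains on the cyclohexanone are trans-diequatorial, so only the trans-fused half-chair can form, and within it the CH2–Pd terminus must take the pseudo-equatorial site while the methyl group takes the pseudo-axial site syn to the angular methyl group, since a palladated carbon cannot be placed 1,3-diaxial to that methyl group. The step needs ring closure to outrun direct Suzuki coupling of the vinylpalladium species, which slow addition of 11 should secure, and needs arylation to outrun 3-exo attack of 12 on the new ring alkene, which is disfavoured because the pseudo-equatorial CH2–Pd bond lies near the nodal plane of that alkene.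

Step 7
Reactants: 13 methyl 4-hydroxy-3-{[(1S,4aS,8aS)-1,2,4a-trimethyl-5-oxo-1,4,4a,5,6,7,8,8a-octahydronaphthalen-1-yl]methyl}benzoate
Product: 14 methyl 4-hydroxy-3-{[(1R,2S,4aS,8aS)-1,2,4a-trimethyl-5-oxodecahydronaphthalen-1-yl]methyl}benzoate
Conditions: H2 (4 atm), 10% Pd/C, EtOAc, rt
Reagents that add atoms: none
Why: Heterogeneous syn-hydrogenation of the trisubstituted ring alkene should occur from the α-face, because the β-face is shielded by the two syn-axial methyl groups on C1 and C4a, which sets C2 (S) with an equatorial methyl group while the ketone, ester and phenol stay inert.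

Step 8
Reactants: 14 methyl 4-hydroxy-3-{[(1R,2S,4aS,8aS)-1,2,4a-trimethyl-5-oxodecahydronaphthalen-1-yl]methyl}benzoate
Product: 15 Dictyoceratin C, methyl 4-hydroxy-3-{[(1R,2S,4aS,8aS)-1,2,4a-trimethyl-5-methylidenedecahydronaphthalen-1-yl]methyl}benzoate
Conditions: Ph3PCH3Br (5 equiv), KHMDS (4.8 equiv), toluene, 0 → 90 °C; then aq. NH4Cl
Reagents that add atoms: methyltriphenylphosphonium bromide, C[P+](c1ccccc1)(c1ccccc1)c1ccccc1.[Br-]
Why: Wittig methylenation of the hindered ketone with excess ylide, in which the phenol is deprotonated first so that the para-phenoxide deactivates the ester, and no stereocentre can epimerise because the only enolisable α-position is a CH2 group.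

Compound list
1 | 2-methylcyclohex-2-en-1-one | CC1=CCCCC1=O | starting material
2 | bromomagnesium (S)-2-methyl-3-(prop-1-en-2-yl)cyclohex-1-en-1-olate | C=C(C)[C@@H]1CCCC(O[Mg]Br)=C1C | intermediate
3 | (S)-trimethyl{[2-methyl-3-(prop-1-en-2-yl)cyclohex-1-en-1-yl]oxy}silane | C=C(C)[C@@H]1CCCC(O[Si](C)(C)C)=C1C | intermediate
4 | but-2-yn-1-ol | CC#CCO | starting material
5 | sodium 3-methyl-2,2-bis(2-methoxyethoxy)-2,5-dihydro-1,2-oxaaluminol-2-uide (cyclic Z-alkenylaluminate) | CC1=CCO[Al-]1(OCCOC)OCCOC.[Na+] | intermediate
6 | (Z)-3-iodobut-2-en-1-ol | C/C(I)=C/CO | intermediate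
7 | (Z)-1-bromo-3-iodobut-2-ene | C/C(I)=C/CBr | intermediate
8 | lithium (S)-2-methyl-3-(prop-1-en-2-yl)cyclohex-1-en-1-olate | C=C(C)[C@@H]1CCCC(O[Li])=C1C | intermediate
9 | (2S,3S)-2-[(2Z)-3-iodobut-2-en-1-yl]-2-methyl-3-(prop-1-en-2-yl)cyclohexan-1-one | C=C(C)[C@@H]1CCCC(=O)[C@@]1(C)C/C=C(/C)I | intermediate
10 | methyl 4-hydroxy-3-iodobenzoate | COC(=O)c1ccc(O)c(I)c1 | starting material
11 | methyl 4-hydroxy-3-(4,4,5,5-tetramethyl-1,3,2-dioxaborolan-2-yl)benzoate | COC(=O)c1ccc(O)c(B2OC(C)(C)C(C)(C)O2)c1 | intermediate
12 | neopentyl σ-alkylpalladium(II) iodide of the octalinone (ligands omitted) | O=C1CCC[C@H]2[C@](C)(C[Pd]I)C(C)=CC[C@]12C | intermediate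
13 | methyl 4-hydroxy-3-{[(1S,4aS,8aS)-1,2,4a-trimethyl-5-oxo-1,4,4a,5,6,7,8,8a-octahydronaphthalen-1-yl]methyl}benzoate | O=C1CCC[C@H]2[C@](C)(Cc3cc(C(=O)OC)ccc3O)C(C)=CC[C@]12C | intermediate
14 | methyl 4-hydroxy-3-{[(1R,2S,4aS,8aS)-1,2,4a-trimethyl-5-oxodecahydronaphthalen-1-yl]methyl}benzoate | O=C1CCC[C@H]2[C@](C)(Cc3cc(C(=O)OC)ccc3O)[C@@H](C)CC[C@]12C | intermediate
15 | Dictyoceratin C | C=C1CCC[C@H]2[C@](C)(Cc3cc(C(=O)OC)ccc3O)[C@@H](C)CC[C@]12C | target

Total steps: 8. Longest linear sequence: 6 (steps 2, 3, 4, 6, 7, 8).

Steps most likely to fail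

1. Step 6 (key step). The vinylpalladium species may be arylated before it cyclises, or the alkylpalladium 12 may be lost before arylation. Loss could occur by 7-endo closure, 3-exo attack on the ring alkene, ketone α-vinylation under the basic conditions, or protodeboronation of 11. The fallback runs from 9 back to 13; it puts the arene on the alkene first and closes the ring with hydride capture. Suzuki–Miyaura vinylation of 10 with potassium vinyltrifluoroborate would give methyl 4-hydroxy-3-vinylbenzoate F1. Cross-metathesis of F1 with the isopropenyl group of 9 (Hoveyda–Grubbs second-generation catalyst, CH2Cl2, 40 °C) would give the styrene methyl 4-hydroxy-3-[(1E)-2-{(1S,2S)-2-[(2Z)-3-iodobut-2-en-1-yl]-2-methyl-3-oxocyclohexyl}prop-1-en-1-yl]benzoate F2. A reductive Heck cyclization of F2 (Pd(OAc)2, PPh3, HCO2Na, DMF, 80 °C) would close ring B 6-exo at the same carbon and reduce the benzylic palladium to CH2, giving 13.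

2. Step 1. Facial selectivity may be poor, or 1,2-addition may compete, when an alkenyl Grignard reagent meets the α-methyl enone. The fallback runs from 1 back to 3. Rhodium(I)/BINAP-catalysed asymmetric 1,4-addition of potassium isopropenyltrifluoroborate to 1 (dioxane/H2O) would give (3R)-2-methyl-3-(prop-1-en-2-yl)cyclohexan-1-one F3 as a mixture of C2 epimers; the descriptor changes, but the spatial arrangement at C3 is that of 3. Enol silylation under equilibrating conditions (TMSCl, NaI, Et3N, MeCN) would then give the more substituted enol ether 3.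

3. Step 8. Olefination of the neopentyl ketone may stay incomplete, and the ylide may be acylated by the methyl ester. The fallback runs from 14 to 15 by Peterson olefination. Addition of Me3SiCH2MgCl/CeCl3 (THF, −78 °C), which should spare the ester, would give the β-hydroxysilane methyl 4-hydroxy-3-({(1R,2S,4aS,8aS)-5-hydroxy-1,2,4a-trimethyl-5-[(trimethylsilyl)methyl]decahydronaphthalen-1-yl}methyl)benzoate F4. Elimination with KH in THF would then give 15.

Further compounds
F1 | step 6 | methyl 4-hydroxy-3-vinylbenzoate | C=Cc1cc(C(=O)OC)ccc1O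
F2 | step 6 | methyl 4-hydroxy-3-[(1E)-2-{(1S,2S)-2-[(2Z)-3-iodobut-2-en-1-yl]-2-methyl-3-oxocyclohexyl}prop-1-en-1-yl]benzoate | COC(=O)c1ccc(O)c(/C=C(\C)[C@@H]2CCCC(=O)[C@@]2(C)C/C=C(/C)I)c1
F3 | step 1 | (3R)-2-methyl-3-(prop-1-en-2-yl)cyclohexan-1-one (C2 epimers) | C=C(C)[C@@H]1CCCC(=O)C1C
F4 | step 8 | methyl 4-hydroxy-3-({(1R,2S,4aS,8aS)-5-hydroxy-1,2,4a-trimethyl-5-[(trimethylsilyl)methyl]decahydronaphthalen-1-yl}methyl)benzoate | C[Si](C)(C)CC1(O)CCC[C@H]2[C@](C)(Cc3cc(C(=O)OC)ccc3O)[C@@H](C)CC[C@]12C
A1 | direct plan | (+)-sclareolide | C[C@]12CCCC(C)(C)[C@@H]1CC[C@@]3(C)OC(=O)C[C@H]23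
A2 | direct plan | (1R,2R,4aS,8aS)-1-(iodomethyl)-2,5,5,8a-tetramethyldecahydronaphthalen-2-ol | C[C@]12CCCC(C)(C)[C@@H]1CC[C@@](C)(O)[C@@H]2CI
A3 | direct plan | methyl 4-acetoxy-3-iodobenzoate | COC(=O)c1ccc(OC(C)=O)c(I)c1
A4 | direct plan | methyl 4-acetoxy-3-{[(1R,2R,4aS,8aS)-2-hydroxy-2,5,5,8a-tetramethyldecahydronaphthalen-1-yl]methyl}benzoate | C[C@]12CCCC(C)(C)[C@@H]1CC[C@@](C)(O)[C@@H]2Cc1cc(C(=O)OC)ccc1OC(C)=O
A5 | direct plan | O-acetyl dictyoceratin C (rearranged 4(11)-ene aryl acetate) | C=C1CCC[C@H]2[C@](C)(Cc3cc(C(=O)OC)ccc3OC(C)=O)[C@@H](C)CC[C@]12C
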